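**Retrosynthetic overview**

1. The target is treated as a longipinane (numbering in the first remark). The two esters, the C2=C3 double bond and the C7/C8/C9 oxygens are installed late: C8–O and C9–O by osmylation of a C8=C9 alkene anti to the C7 oxygen, and C7–OH by reagent-controlled reduction of a tricyclic C8-ene-1,7-dione.
2. That ene-dione is the dehydration product of a tricyclic 9-hydroxy-1,7-diketone. In it, bonds C5–C6 and C10–C11 are cut together, which opens the seven-membered ring and the cyclobutane at once and leaves a monocyclic 4,5-disubstituted cyclohex-2-enone whose side chain ends in an isopropenyl ketone and carries a trisubstituted oxirane (C9–O–C10).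
3. Enabling feature: the C1 ketone of the six-membered ring C1–C2–C3–C4–C5–C11 is β to C5 and α to C11. As an enone it accepts the C6 enolate at C5 (1,5-dicarbonyl relation C7/C1), and the C11 enolate so formed opens the oxirane at C10 (γ-hydroxy ketone relation C1/C9–O); oxirane strain pays for the cyclobutane.
4. Ring order: six-membered ring first by a catalytic enantioselective Diels–Alder reaction (sets C3, C4); then seven-membered ring and cyclobutane together in the key step (sets C5, C10, C11).
5. The side chain is grown from the Diels–Alder aldehyde through an alkyne, an epoxide opening and an iron-catalysed syn-methylmagnesiation that fixes the Z trisubstituted alkene; the oxirane comes from a Shi epoxidation.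

Key step: step 10

Remark (naming): tricyclic compounds are named as longipinanes. C1–C2–C3 is the three-carbon bridge (C1 carbonyl carbon, C3 bearing a methyl) between the cyclobutane bridgeheads C11 and C4; the cyclobutane is C4–C5–C11–C10; C5 carries C6 (gem-dimethyl), C10 carries a methyl and C9; C6–C7–C8–C9 completes the seven-membered ring. At C7–C9, α means the side facing C11 and β the side facing C4; absolute configuration is as in the SMILES.

Remark (epimers): epoxide 7 is used racemic, so the carbinol carbon that becomes C7 is a 1:1 epimer mixture in 9–12; both epimers converge when it is oxidised in step 9.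

Remark (catalyst sense): in steps 2 and 8 the catalyst enantiomer is the one that delivers the configuration drawn; if the facial sense proves opposite, the mirror-image catalyst is used.

**Route**

Step 1
Reactants: 1 but-3-en-2-one
Product: 2 2-{[tri(propan-2-yl)silyl]oxy}buta-1,3-diene
Conditions: iPr3SiOTf, Et3N, Et2O, 0 °C to rt
Reagents that add atoms: triisopropylsilyl trifluoromethanesulfonate, CC(C)[Si](OS(=O)(=O)C(F)(F)F)(C(C)C)C(C)C
Why: Silyl enol ether formation by soft enolisation of the methyl ketone gives the 2-silyloxy diene, the bulky silyl group being chosen to survive steps 2 to 6; no stereocentre is formed.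

Step 2
Reactants: 2 2-{[tri(propan-2-yl)silyl]oxy}buta-1,3-diene; 3 (2E)-but-2-enal
Product: 4 (1R,6R)-6-methyl-4-{[tri(propan-2-yl)silyl]oxy}cyclohex-3-ene-1-carbaldehyde
Conditions: oxazaborolidinium triflimide from (S)-α,α-diphenylprolinol, o-tolylboroxine and Tf2NH (20 mol %), CH2Cl2, −78 to −40 °C
Reagents that add atoms: none
Why: Lewis-acid-catalysed Diels–Alder reaction in which the nucleophilic diene terminus bonds to the β-carbon of the enal ("para" adduct), the E dienophile fixes the trans relation of CHO and CH3, and the chiral oxazaborolidinium shields one enal face to set both centres in the absolute sense.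

Step 3
Reactants: 4 (1R,6R)-6-methyl-4-{[tri(propan-2-yl)silyl]oxy}cyclohex-3-ene-1-carbaldehyde
Product: 5 (4R,5R)-4-ethynyl-5-methyl-1-{[tri(propan-2-yl)silyl]oxy}cyclohex-1-ene
Conditions: dimethyl (1-diazo-2-oxopropyl)phosphonate, K2CO3, MeOH, 0 °C to rt
Reagents that add atoms: dimethyl (1-diazo-2-oxopropyl)phosphonate, CC(=O)C(=[N+]=[N-])P(=O)(OC)OC
Why: Seyferth–Gilbert homologation with the Ohira–Bestmann reagent converts the aldehyde into the terminal alkyne under mildly basic conditions that the silyl enol ether tolerates, the α-centre keeping the thermodynamically preferred trans arrangement.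

Step 4
Reactants: 6 2-methylprop-2-enal
Product: 7 (RS)-2-(prop-1-en-2-yl)oxirane
Conditions: Me3S+ I−, NaH, DMSO/THF, 0 °C; distillation
Reagents that add atoms: trimethylsulfonium iodide, C[S+](C)C.[I-]
Why: Corey–Chaykovsky epoxidation, in which the sulfonium ylide adds 1,2 to the enal carbonyl and closes to the vinyl oxirane (racemic; this centre is destroyed in step 9).

Step 5
Reactants: 5 (4R,5R)-4-ethynyl-5-methyl-1-{[tri(propan-2-yl)silyl]oxy}cyclohex-1-ene; 7 (RS)-2-(prop-1-en-2-yl)oxirane
Product: 9 (4RS)-5-methyl-1-[(1R,6R)-6-methyl-4-{[tri(propan-2-yl)silyl]oxy}cyclohex-3-en-1-yl]hex-5-en-1-yn-4-ol, via lithium acetylide 8 (not isolated)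
Conditions: n-BuLi, THF, −78 °C; then 7, DMPU, −78 °C to rt; aq. NH4Cl
Reagents that add atoms: none
Why: Deprotonation of the terminal alkyne and SN2 opening of the epoxide at its CH2 carbon by the acetylide (epoxide alkynylation), run without Lewis acid so that the allylic epoxide carbon is not attacked.

Step 6
Reactants: 9 (4RS)-5-methyl-1-[(1R,6R)-6-methyl-4-{[tri(propan-2-yl)silyl]oxy}cyclohex-3-en-1-yl]hex-5-en-1-yn-4-ol
Product: 10 (3RS,5Z)-2-methyl-6-[(1R,6R)-6-methyl-4-{[tri(propan-2-yl)silyl]oxy}cyclohex-3-en-1-yl]hepta-1,5-dien-3-ol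
Conditions: Fe(acac)3 (15 mol %), MeMgBr (5 equiv), THF, −20 to 0 °C; aq. NH4Cl
Reagents that add atoms: methylmagnesium bromide, C[Mg]Br
Why: Iron-catalysed, alkoxide-directed syn-carbomagnesiation of the alkyne delivers methyl to the alkyne carbon distal to the alkoxide and magnesium to the proximal one (chelate), so protonation gives the trisubstituted alkene with the ring and the CH2 chain cis (Z).

Step 7
Reactants: 10 (3RS,5Z)-2-methyl-6-[(1R,6R)-6-methyl-4-{[tri(propan-2-yl)silyl]oxy}cyclohex-3-en-1-yl]hepta-1,5-dien-3-ol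
Product: 11 (4S,5R)-4-[(2Z,5RS)-5-hydroxy-6-methylhepta-2,6-dien-2-yl]-5-methylcyclohex-2-en-1-one
Conditions: Pd(OAc)2 (1.1 equiv), MeCN, 40 °C
Reagents that add atoms: none
Why: Saegusa–Ito oxidation of the regiodefined Diels–Alder silyl enol ether places the enone double bond between C5 and C11 (β-hydride elimination from C5), which enolisation of the free ketone could not do selectively.

Step 8
Reactants: 11 (4S,5R)-4-[(2Z,5RS)-5-hydroxy-6-methylhepta-2,6-dien-2-yl]-5-methylcyclohex-2-en-1-one
Product: 12 (4S,5R)-4-{(2R,3S)-3-[(2RS)-2-hydroxy-3-methylbut-3-en-1-yl]-2-methyloxiran-2-yl}-5-methylcyclohex-2-en-1-one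
Conditions: fructose-derived Shi ketone (30 mol %), Oxone, K2CO3, Bu4NHSO4, MeCN/dimethoxymethane/aq. buffer pH 10, −10 to 0 °C
Reagents that add atoms: potassium peroxymonosulfate (active oxidant of Oxone), [K+].[O-]S(=O)(=O)OO
Why: Shi epoxidation, in which the chiral dioxirane epoxidises the electron-rich trisubstituted Z alkene in preference to the 1,1-disubstituted and enone double bonds, syn-stereospecifically (cis oxirane) and on the face chosen by the catalyst enantiomer.

Step 9
Reactants: 12 (4S,5R)-4-{(2R,3S)-3-[(2RS)-2-hydroxy-3-methylbut-3-en-1-yl]-2-methyloxiran-2-yl}-5-methylcyclohex-2-en-1-one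
Product: 13 (4S,5R)-5-methyl-4-[(2R,3S)-2-methyl-3-(3-methyl-2-oxobut-3-en-1-yl)oxiran-2-yl]cyclohex-2-en-1-one
Conditions: Dess–Martin periodinane, NaHCO3, CH2Cl2, 0 °C
Reagents that add atoms: none
Why: Dess–Martin oxidation of the allylic alcohol under buffered neutral conditions converges both carbinol epimers on the isopropenyl ketone without exposing the base-sensitive β,γ-epoxy ketone to base.

Step 10
Reactants: 13 (4S,5R)-5-methyl-4-[(2R,3S)-2-methyl-3-(3-methyl-2-oxobut-3-en-1-yl)oxiran-2-yl]cyclohex-2-en-1-one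
Product: 18 (3R)-9β-hydroxylongipinane-1,7-dione, via acyclic copper enolate 14 (not isolated), via bicyclic copper enolate 15 (not isolated), via bicyclic trimethylsilyl enol ether 16 (not isolated), via tricyclic 9-O-trimethylsilyl ether 17 (not isolated)
Conditions: [(Ph3P)CuH]6 (0.18 equiv, 1.1 equiv hydride), toluene/THF, −40 to 0 °C; then Me3SiOTf (1.3 equiv), CH2Cl2, −78 to −40 °C; aq. citric acid
Reagents that add atoms: none
Why: Proposed new method: hydride from [(Ph3P)CuH]6 adds to the β-unsubstituted isopropenyl ketone faster than to the β-substituted ring enone and gives the tetrasubstituted copper enolate 14 regiospecifically, which adds in a 7-(enolendo)-exo-trig Michael reaction to C5 of the cyclohexenone (closest known type: copper-hydride reductive Michael cyclisation); the C11 enolate 15, silylated to 16, then opens the Me3SiOTf-activated oxirane at its tertiary carbon C10 in a 4-(enolexo)-exo-tet closure (closest known types: the epoxynitrile cyclisation to cyclobutanes and the Lewis-acid alkylation of silyl enol ethers by epoxides). The seven-membered ring C4–C5–C6–C7–C8–C9–C10 closes first through the C6–C5 bond and the cyclobutane C4–C5–C11–C10 second through the C11–C10 bond, the strain of the oxirane paying for the bicyclo[3.1.1]heptanone. C5 is set by axial attack on the enone anti to the pseudoaxial C4–H, which places C6 cis to the side chain on C4; C11 and C10 are set by the closure itself, because C10 can bridge C4 and C11 on one face only and C9, already in the seven-membered ring, must stay on the face away from the C1–C3 bridge, which puts the C10 methyl syn to that bridge. The (2R,3S)-oxirane is chosen so that its oxygen lies anti to the incoming C11, so an SN2-like and an ion-pair pathway both converge on 18 with a 9β-hydroxyl, a centre that is erased in step 11. The selectivity needed is secured by the substrate: attack of C6 on the oxirane would be a 4- or 5-(enolendo) closure joining two fully substituted carbons, O-alkylation through the C1 enolate oxygen would give a bridgehead enol ether, and the acidic C8–H next to the C7 ketone never meets a free basic enolate because the cascade runs through copper and silyl enolates.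

Step 11
Reactants: 18 (3R)-9β-hydroxylongipinane-1,7-dione
Product: 20 (3R)-longipin-8-ene-1,7-dione, via 9β-mesylate 19 (not isolated)
Conditions: MsCl, Et3N, CH2Cl2, 0 °C; then DBU, rt
Reagents that add atoms: none
Why: Sulfonylation of the 9β-hydroxyl followed by E1cB elimination through the C7 enolate gives the conjugated cis-cycloheptenone, C8 being the only position with a β-hydrogen because C10 is quaternary.

Step 12
Reactants: 20 (3R)-longipin-8-ene-1,7-dione
Product: 21 (3S)-1-[(tert-butyldimethylsilyl)oxy]longipina-1,8-dien-7-one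
Conditions: tBuMe2SiOTf, Et3N, CH2Cl2, −78 to 0 °C
Reagents that add atoms: tert-butyldimethylsilyl trifluoromethanesulfonate, CC(C)(C)[Si](C)(C)OS(=O)(=O)C(F)(F)F
Why: Silyl enol ether formation by soft enolisation: C1 can enolise only towards C2 because C11 is a cyclobutane bridgehead, and the C7 enone has no enolisable position (C6 and C10 quaternary), so C1 is protected for step 13 and pre-activated for step 15.

Step 13
Reactants: 21 (3S)-1-[(tert-butyldimethylsilyl)oxy]longipina-1,8-dien-7-one
Product: 22 (3S)-1-[(tert-butyldimethylsilyl)oxy]longipina-1,8-dien-7β-ol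
Conditions: (S)-2-methyl-CBS-oxazaborolidine (1.0 equiv), catecholborane, toluene, −78 °C
Reagents that add atoms: none
Why: Corey–Bakshi–Shibata reduction of the only free carbonyl, in which the quaternary C6 acts as the large and the vinylic C8 as the small substituent, so the catalyst rather than the nearly mirror-symmetric tricyclic framework should set the 7β (7R) carbinol.

Step 14
Reactants: 22 (3S)-1-[(tert-butyldimethylsilyl)oxy]longipina-1,8-dien-7β-ol
Product: 23 (3S)-1,7β-bis[(tert-butyldimethylsilyl)oxy]longipina-1,8-diene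
Conditions: tBuMe2SiOTf, 2,6-lutidine, CH2Cl2, 0 °C
Reagents that add atoms: tert-butyldimethylsilyl trifluoromethanesulfonate, CC(C)(C)[Si](C)(C)OS(=O)(=O)C(F)(F)F
Why: Silylation of the hindered allylic alcohol, which keeps the C7 oxygen out of the later acylations and makes it the bulky group that steers the osmylation.

Step 15
Reactants: 23 (3S)-1,7β-bis[(tert-butyldimethylsilyl)oxy]longipina-1,8-diene
Product: 24 7β-[(tert-butyldimethylsilyl)oxy]longipina-2,8-dien-1-one
Conditions: Pd(OAc)2 (1.1 equiv), MeCN/CH2Cl2, rt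
Reagents that add atoms: none
Why: Saegusa–Ito oxidation of the C1 silyl enol ether gives the C2=C3 enone by β-hydride elimination from C3–H, removing the C3 stereocentre.

Step 16
Reactants: 24 7β-[(tert-butyldimethylsilyl)oxy]longipina-2,8-dien-1-one
Product: 25 7β-[(tert-butyldimethylsilyl)oxy]-8α,9α-dihydroxylongipin-2-en-1-one
Conditions: OsO4 (10 mol %), N-methylmorpholine N-oxide, acetone/H2O, rt
Reagents that add atoms: osmium tetroxide, O=[Os](=O)(=O)=O; N-methylmorpholine N-oxide, C[N+]1([O-])CCOCC1; water, O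
Why: Upjohn dihydroxylation: osmium tetroxide adds to the C8=C9 double bond on the face anti to the bulky allylic C7 silyloxy group (the usual anti rule for osmylation of cyclic allylic ethers), giving the 8α,9α-cis-diol and leaving the electron-poor trisubstituted enone untouched.

Step 17
Reactants: 25 7β-[(tert-butyldimethylsilyl)oxy]-8α,9α-dihydroxylongipin-2-en-1-one; 26 (2Z)-2-methylbut-2-enoic acid (angelic acid)
Product: 27 8α-angeloyloxy-7β-[(tert-butyldimethylsilyl)oxy]-9α-hydroxylongipin-2-en-1-one
Conditions: 26, 2,4,6-trichlorobenzoyl chloride, Et3N, toluene, rt; then 25, 75 °C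
Reagents that add atoms: none
Why: Yamaguchi-type mixed-anhydride esterification, which acylates without base-induced angelate-to-tiglate isomerisation; the C8 hydroxyl, flanked by two CH carbons, should react before the neopentyl C9 hydroxyl next to quaternary C10.

Step 18
Reactants: 27 8α-angeloyloxy-7β-[(tert-butyldimethylsilyl)oxy]-9α-hydroxylongipin-2-en-1-one; 28 3-methylbutanoyl chloride
Product: 29 8α-angeloyloxy-7β-[(tert-butyldimethylsilyl)oxy]-9α-(3-methylbutanoyloxy)longipin-2-en-1-one
Conditions: 28, pyridine, DMAP (cat.), CH2Cl2, 0 °C to rt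
Reagents that add atoms: none
Why: Nucleophile-catalysed acylation of the remaining hindered C9 hydroxyl with the saturated acid chloride.

Step 19
Reactants: 29 8α-angeloyloxy-7β-[(tert-butyldimethylsilyl)oxy]-9α-(3-methylbutanoyloxy)longipin-2-en-1-one
Product: 30 8α-angeloyloxy-7β-hydroxy-9α-(3-methylbutanoyloxy)longipin-2-en-1-one
Conditions: HF·pyridine, THF, 0 °C to rt
Reagents that add atoms: none
Why: Fluoride-mediated desilylation under mildly acidic conditions frees the 7β-hydroxyl without acyl migration or angelate isomerisation.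

**Compound list**

1 | but-3-en-2-one | C=CC(C)=O | starting material
2 | 2-{[tri(propan-2-yl)silyl]oxy}buta-1,3-diene | C=CC(=C)O[Si](C(C)C)(C(C)C)C(C)C | intermediate
3 | (2E)-but-2-enal | C/C=C/C=O | starting material
4 | (1R,6R)-6-methyl-4-{[tri(propan-2-yl)silyl]oxy}cyclohex-3-ene-1-carbaldehyde | O=C[C@H]1[C@H](C)CC(O[Si](C(C)C)(C(C)C)C(C)C)=CC1 | intermediate
5 | (4R,5R)-4-ethynyl-5-methyl-1-{[tri(propan-2-yl)silyl]oxy}cyclohex-1-ene | C#C[C@H]1[C@H](C)CC(O[Si](C(C)C)(C(C)C)C(C)C)=CC1 | intermediate
6 | 2-methylprop-2-enal | C=C(C)C=O | starting material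
7 | (RS)-2-(prop-1-en-2-yl)oxirane | C=C(C)C1CO1 | intermediate
8 | lithium acetylide of 5 | [Li]C#C[C@H]1[C@H](C)CC(O[Si](C(C)C)(C(C)C)C(C)C)=CC1 | intermediate
9 | (4RS)-5-methyl-1-[(1R,6R)-6-methyl-4-{[tri(propan-2-yl)silyl]oxy}cyclohex-3-en-1-yl]hex-5-en-1-yn-4-ol | C=C(C)C(O)CC#C[C@H]1[C@H](C)CC(O[Si](C(C)C)(C(C)C)C(C)C)=CC1 | intermediate
10 | (3RS,5Z)-2-methyl-6-[(1R,6R)-6-methyl-4-{[tri(propan-2-yl)silyl]oxy}cyclohex-3-en-1-yl]hepta-1,5-dien-3-ol | C=C(C)C(O)C/C=C(/C)[C@H]1[C@H](C)CC(O[Si](C(C)C)(C(C)C)C(C)C)=CC1 | intermediate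
11 | (4S,5R)-4-[(2Z,5RS)-5-hydroxy-6-methylhepta-2,6-dien-2-yl]-5-methylcyclohex-2-en-1-one | C=C(C)C(O)C/C=C(/C)[C@@H]1C=CC(=O)C[C@H]1C | intermediate
12 | (4S,5R)-4-{(2R,3S)-3-[(2RS)-2-hydroxy-3-methylbut-3-en-1-yl]-2-methyloxiran-2-yl}-5-methylcyclohex-2-en-1-one | C=C(C)C(O)C[C@@H]1O[C@]1(C)[C@@H]2C=CC(=O)C[C@H]2C | intermediate
13 | (4S,5R)-5-methyl-4-[(2R,3S)-2-methyl-3-(3-methyl-2-oxobut-3-en-1-yl)oxiran-2-yl]cyclohex-2-en-1-one | C=C(C)C(=O)C[C@@H]1O[C@]1(C)[C@@H]2C=CC(=O)C[C@H]2C | intermediate
14 | O-copper C6=C7 enolate formed by conjugate reduction of 13 (monovalent copper) | CC(C)=C(O[Cu])C[C@@H]1O[C@]1(C)[C@@H]2C=CC(=O)C[C@H]2C | intermediate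
15 | O-copper C1=C11 enolate of (3R,9S,10R)-9,10-epoxy-10,11-secolongipinane-1,7-dione (cis-fused Michael adduct) | C1C(=O)C(C)(C)[C@@H]2C=C(O[Cu])C[C@@H](C)[C@@H]2[C@@]3(C)O[C@@H]13 | intermediate
16 | (3R,9S,10R)-9,10-epoxy-1-[(trimethylsilyl)oxy]-10,11-secolongipin-1(11)-en-7-one | C1C(=O)C(C)(C)[C@@H]2C=C(O[Si](C)(C)C)C[C@@H](C)[C@@H]2[C@@]3(C)O[C@@H]13 | intermediate
17 | (3R)-9β-[(trimethylsilyl)oxy]longipinane-1,7-dione | C1C(=O)C(C)(C)[C@@H]2[C@H]3C(=O)C[C@@H](C)[C@@H]2[C@@]3(C)[C@H]1O[Si](C)(C)C | intermediate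
18 | (3R)-9β-hydroxylongipinane-1,7-dione | C1C(=O)C(C)(C)[C@@H]2[C@H]3C(=O)C[C@@H](C)[C@@H]2[C@@]3(C)[C@H]1O | intermediate
19 | (3R)-9β-[(methylsulfonyl)oxy]longipinane-1,7-dione | C1C(=O)C(C)(C)[C@@H]2[C@H]3C(=O)C[C@@H](C)[C@@H]2[C@@]3(C)[C@H]1OS(C)(=O)=O | intermediate
20 | (3R)-longipin-8-ene-1,7-dione | C1=CC(=O)C(C)(C)[C@@H]2[C@H]3C(=O)C[C@@H](C)[C@@H]2[C@@]13C | intermediate
21 | (3S)-1-[(tert-butyldimethylsilyl)oxy]longipina-1,8-dien-7-one | C1=CC(=O)C(C)(C)[C@@H]2[C@H]3C(O[Si](C)(C)C(C)(C)C)=C[C@@H](C)[C@@H]2[C@@]13C | intermediate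
22 | (3S)-1-[(tert-butyldimethylsilyl)oxy]longipina-1,8-dien-7β-ol | C1=C[C@@H](O)C(C)(C)[C@@H]2[C@H]3C(O[Si](C)(C)C(C)(C)C)=C[C@@H](C)[C@@H]2[C@@]13C | intermediate
23 | (3S)-1,7β-bis[(tert-butyldimethylsilyl)oxy]longipina-1,8-diene | C1=C[C@@H](O[Si](C)(C)C(C)(C)C)C(C)(C)[C@@H]2[C@H]3C(O[Si](C)(C)C(C)(C)C)=C[C@@H](C)[C@@H]2[C@@]13C | intermediate
24 | 7β-[(tert-butyldimethylsilyl)oxy]longipina-2,8-dien-1-one | C1=C[C@@H](O[Si](C)(C)C(C)(C)C)C(C)(C)[C@@H]2[C@H]3C(=O)C=C(C)[C@@H]2[C@@]13C | intermediate
25 | 7β-[(tert-butyldimethylsilyl)oxy]-8α,9α-dihydroxylongipin-2-en-1-one | O[C@@H]1[C@@H](O[Si](C)(C)C(C)(C)C)C(C)(C)[C@@H]2[C@H]3C(=O)C=C(C)[C@@H]2[C@@]3(C)[C@@H]1O | intermediate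
26 | (2Z)-2-methylbut-2-enoic acid (angelic acid) | C/C=C(/C)C(=O)O | starting material
27 | 8α-angeloyloxy-7β-[(tert-butyldimethylsilyl)oxy]-9α-hydroxylongipin-2-en-1-one | C/C=C(/C)C(=O)O[C@@H]1[C@@H](O[Si](C)(C)C(C)(C)C)C(C)(C)[C@@H]2[C@H]3C(=O)C=C(C)[C@@H]2[C@@]3(C)[C@@H]1O | intermediate
28 | 3-methylbutanoyl chloride | CC(C)CC(=O)Cl | starting material
29 | 8α-angeloyloxy-7β-[(tert-butyldimethylsilyl)oxy]-9α-(3-methylbutanoyloxy)longipin-2-en-1-one | C/C=C(/C)C(=O)O[C@@H]1[C@@H](O[Si](C)(C)C(C)(C)C)C(C)(C)[C@@H]2[C@H]3C(=O)C=C(C)[C@@H]2[C@@]3(C)[C@@H]1OC(=O)CC(C)C | intermediate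
30 | 8α-angeloyloxy-7β-hydroxy-9α-(3-methylbutanoyloxy)longipin-2-en-1-one | C/C=C(/C)C(=O)O[C@@H]1[C@@H](O)C(C)(C)[C@@H]2[C@H]3C(=O)C=C(C)[C@@H]2[C@@]3(C)[C@@H]1OC(=O)CC(C)C | target

**Step count and risks**

Total step count: 19. Longest linear sequence: 18 steps (steps 1–3 and 5–19; step 4 is a one-step branch).

Steps most likely to fail:

1. Step 10 (proposed new method). The hindered copper enolate may add too slowly to the enone, and once the oxirane is activated a 1,2-hydride shift to a ketone may outrun the four-membered ring closure. Fallback with known reaction types, run as two isolated stages: 13 is subjected to the copper-hydride reductive Michael cyclisation alone and the enolate is trapped with Et3SiCl to give the isolable triethylsilyl enol ether of the cis-fused Michael adduct F1. F1 is then closed by the classical stoichiometric Lewis-acid alkylation of a silyl enol ether with an epoxide (TiCl4, CH2Cl2, −78 °C), which returns to the route at 18.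

2. Step 17. Site selectivity between the two secondary hydroxyls may be poor, and the angelate may isomerise to the tiglate if base and heat are prolonged. Fallback: 25 is converted with Bu2SnO (toluene, reflux, water removal) into the 8,9-O-dibutylstannylene acetal F2, whose tin–oxygen activation directs acylation by the preformed angelic 2,4,6-trichlorobenzoic anhydride to the less hindered O8 at room temperature, returning to the route at 27.

3. Step 2. The strongly acidic catalyst may cleave the silyl enol ether of the diene, and facial discrimination with a β-substituted enal may be modest. Fallback with auxiliary control: diene 2 is combined with (4R)-4-benzyl-3-[(2E)-but-2-enoyl]-1,3-oxazolidin-2-one under Et2AlCl (CH2Cl2, −78 °C) to give the N-acyl oxazolidinone cycloadduct F3. Reductive removal of the auxiliary with LiBH4 (THF/MeOH) gives the primary alcohol F4, and Dess–Martin oxidation returns to the route at 4.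

Further compounds
F1 | step 10 | (3R,9S,10R)-9,10-epoxy-1-[(triethylsilyl)oxy]-10,11-secolongipin-1(11)-en-7-one | C1C(=O)C(C)(C)[C@@H]2C=C(O[Si](CC)(CC)CC)C[C@@H](C)[C@@H]2[C@@]3(C)O[C@@H]13
F2 | step 17 | 8α,9α-O-(dibutylstannanediyl) acetal of 25 | CCCC[Sn]1(CCCC)O[C@@H]2[C@@H](O[Si](C)(C)C(C)(C)C)C(C)(C)[C@@H]3[C@H]4C(=O)C=C(C)[C@@H]3[C@@]4(C)[C@@H]2O1
F3 | step 2 | (4R)-4-benzyl-3-{[(1R,6R)-6-methyl-4-{[tri(propan-2-yl)silyl]oxy}cyclohex-3-en-1-yl]carbonyl}-1,3-oxazolidin-2-one | O=C([C@H]1[C@H](C)CC(O[Si](C(C)C)(C(C)C)C(C)C)=CC1)N1[C@H](Cc2ccccc2)COC1=O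
F4 | step 2 | [(1R,6R)-6-methyl-4-{[tri(propan-2-yl)silyl]oxy}cyclohex-3-en-1-yl]methanol | OC[C@H]1[C@H](C)CC(O[Si](C(C)C)(C(C)C)C(C)C)=CC1
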